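## Analysis of the target

Locants follow cyclopenta[c]pyridine (C1, N2, C3, C4, C4a, C5, C6, C7, C7a); the linker is numbered C1'–C8'. "β" means the face of H4a and H7a.

- The target is the diester of (2E,6E)-2,6-dimethylocta-2,6-dienedioic acid with two identical amino alcohols, (4R,4aS,6R,7S,7aR)-2,4,7-trimethyloctahydro-1H-cyclopenta[c]pyridin-6-ol. The chain is unsymmetrical (α-methyl enoate at C1', β-methyl enoate at C8'), but both ends carry the same alcohol, so the two acid termini need not be told apart.
- Each bicycle is a cis-fused cyclopentane (C4a–C5–C6–C7–C7a) and N-methylpiperidine (C1–N2–C3–C4–C4a–C7a) with five contiguous stereocentres. H4, H4a, H7a, the C7 methyl and the C6 oxygen all lie on the β face; the C4 methyl and H7 lie on the α face.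
- The C4 methyl is therefore cis to C5 (an all-cis 3,4,5-trisubstituted piperidine). Forming a C–C bond next to an existing C4 centre tends to give the opposite relationship, so this arrangement is best written by delivering hydrogen to sp2 carbons C4 and C4a.
- H7 and H7a are trans, so C7 cannot come from the same syn addition. It is α to C6, however, and its configuration (methyl trans to C1, on the convex face) is the thermodynamic one of a C6 ketone.
- The C6–O bond is cis to the C7 methyl on the convex face. Small hydrides attack a C6 ketone from that face and give the opposite alcohol, so the oxygen must arrive with inversion.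
- The feature that invites the key step: C6 is an oxygenated ring carbon flanked by C5H2 and the methyl-bearing C7, in a cyclopentane fused at C4a–C7a to the nitrogen ring. This is the retron of a [2+2+1] cyclocarbonylation (C6 = CO, C7–C7a = a but-2-ynyl alkyne, C4a–C5 = a terminal C=C). If C4=C4a is the second double bond of an allene, the whole ring system can be made with no stereocentre at all.
- Sensitive groups are the two E-enoate esters (hydride, base, conjugate addition) and the two tertiary amines (they bind Rh, B and Ir reagents). The esters are therefore made last and nitrogen is carried as a carbamate.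
- The main difficulty is ten stereocentres in two identical sets of five, which must be enantiopure before the union, otherwise diastereomeric diesters form.

## Retrosynthetic reasoning

**20 ⇒ 2 × 12 + 17.** The two C6–O(alkyl) bonds are cut, not the acyl C–O bonds. A double Mitsunobu reaction then forms both ester bonds and sets both C6 centres by inversion, so the alcohol needed is 12, the C6 epimer that hydride reduction gives naturally. Putting the enoates in last keeps them away from every hydride and hydrogenation step.

**12 ⇒ 10.** The C6–H bond and the three N–CH3 hydrogens are cut. One aluminium hydride step reduces the ketone (through 11) and turns the Boc carbonyl into the N-methyl carbon, so no separate deprotection or methylation is needed.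

**10 ⇒ 9 ⇒ 8.** C7 is epimerised through the C6 ketone (9 to 10) and the ketone comes from alcohol 8. The carbinol centre of 8 is used only as a relay and is erased after it has done its work.

**8 ⇒ 7.** Four C–H bonds (C4, C4a, C7, C7a) are cut on one face. The single carbinol centre of 7 directs hydrogen to both tetrasubstituted alkenes, which writes the all-cis H4/H4a/H7a array.

**7 ⇒ 6.** The C6–H bond is cut. Ketone 6 is achiral, so one reagent-controlled carbonyl reduction introduces all the absolute stereochemistry of the route.

**6 ⇒ 5 (key).** Three C–C bonds are cut: C7a–C4a, C5–C6 and C6–C7. Both rings open to the acyclic allenyne 5, and C6 is delivered as a carbonyl ligand of the metal. Cutting here removes every ring and every stereochemical problem from the precursor.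

**5 ⇒ 4 ⇒ 2 + 3; 2 ⇐ 1.** The allene is cut at the C4–CH3 bond (SN2′ methyl transfer to propargylic chloride 4). 4 is cut at N–C3 into carbamate 2 and the symmetrical dichloride 3.

**17 ⇒ 16 ⇒ 15 ⇒ 14 ⇒ 13.** The diacid is geranyl acetate (13) oxidised at both ends. The E-selective allylic oxidation of the terminal methyl sets the C2'=C3' geometry, and the C6'=C7' geometry is bought with 13.

## Alternatives that were turned down

**Alternative 1:** (textbook) Disconnection at both acyl C–O bonds, to the (6R)-amino alcohol A1 and the diacid dichloride A2. The bicycle of A1 would come from a Robinson-type cyclopentenone annulation: a commercial N-Boc-3-methyl-4-piperidone is alkylated and the resulting 1,4-diketone is closed by intramolecular aldol condensation (forming C4a=C5) to enone A3. Turned down for three reasons: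
- The key step sets nothing. C4, C7 and C7a of A3 are all enolisable or dienolisable, so A3 is racemic and a resolution is unavoidable.
- The C4/C4a relationship would hang on hydrogenating a trisubstituted alkene between two epimerisable centres.
- Acylation needs A1, whose C6 configuration is the one hydride reduction does not give, so an extra inversion is added to an already longer sequence.

**Alternative 2:** Disconnection of C7a–C4a, C5–C6 and C6–C7 by a cobalt-mediated Pauson–Khand reaction of the chiral 1,7-enyne A4, which carries the C4 methyl as an allylic stereocentre, to give enone A5. This is the shortest route on paper. Turned down because the stereocentre works against the target. In a chair-like insertion with C5 equatorial, the allylic methyl goes equatorial, trans to the new C4a–C5 bond, which is the (4R,4aR) isomer A5; the target needs the methyl cis to C5. Methyl versus hydrogen is in any case a weak 1,2-control element, and neither C4 nor C4a can be corrected afterwards without losing the only source of chirality.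

**Alternative 3:** Disconnection of both C–N bonds (N2–C1 and N2–C3): biomimetic double reductive amination of the iridodial-type 1,5-dialdehyde A6 with a methylammonium source. A6 would come from an intramolecular Michael cyclisation of an acyclic enal-aldehyde. Turned down for three reasons:
- The ring-closing step forms no C–C bond and no stereocentre.
- C4 and C7a are α to the aldehydes of A6 and equilibrate through enamines during the amination, and the all-cis piperidine is not clearly the thermodynamic product.
- The C6–O/C7–CH3 pair would have to be built on an open chain (crotylation, protection, two oxidations) before the cyclopentane even exists, which costs more steps than the whole route chosen here.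

Key step: step 4

Remark on the chemistry: the sense of induction in step 5 is assigned on the assumption that the methyl-substituted alkenyl branch (C7) acts as the larger ketone substituent in the oxazaborolidine model.

## Route

Step 1
Reactants: 1 but-2-yn-1-amine hydrochloride
Product: 2 tert-butyl but-2-yn-1-ylcarbamate
Conditions: Boc2O, Et3N, CH2Cl2, 0 °C to rt
Reagents that add atoms: di-tert-butyl dicarbonate, CC(C)(C)OC(=O)OC(=O)OC(C)(C)C
Why: Standard N-acylation to the carbamate. The Boc group makes nitrogen non-basic for the Rh, B and Ir steps, and its carbonyl carbon later becomes the N-methyl carbon.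

Step 2
Reactants: 2 tert-butyl but-2-yn-1-ylcarbamate; 3 1,4-dichlorobut-2-yne (3 equiv)
Product: 4 tert-butyl but-2-yn-1-yl(4-chlorobut-2-yn-1-yl)carbamate
Conditions: NaH, DMF, 0 °C; then 3, 0 °C to rt
Reagents that add atoms: none
Why: SN2 N-alkylation of the carbamate anion by a primary propargylic chloride. The excess of the symmetrical dichloride suppresses double substitution.

Step 3
Reactants: 4 tert-butyl but-2-yn-1-yl(4-chlorobut-2-yn-1-yl)carbamate
Product: 5 tert-butyl but-2-yn-1-yl(2-methylbuta-2,3-dien-1-yl)carbamate
Conditions: MeMgBr, CuBr·SMe2 (cat.), LiBr, THF, −78 to −20 °C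
Reagents that add atoms: methylmagnesium bromide, C[Mg]Br
Why: Copper-mediated SN2′ substitution of the propargylic chloride puts the methyl on the remote alkyne carbon and gives the 1,1-disubstituted allene. The carbamate and the chloride-free butynyl arm are inert at this temperature.

Step 4
Reactants: 5 tert-butyl but-2-yn-1-yl(2-methylbuta-2,3-dien-1-yl)carbamate
Product: 6 tert-butyl 4,7-dimethyl-6-oxo-1,3,5,6-tetrahydro-2H-cyclopenta[c]pyridine-2-carboxylate
Conditions: [Rh(CO)2Cl]2 (5 mol %), CO (1 atm), toluene, 90 °C
Reagents that add atoms: carbon monoxide, [C-]#[O+]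
Why: Rh(I) binds the alkyne and the distal C4a=C5 π-bond of the allene and undergoes oxidative cyclisation to a rhodacyclopentene, forming C7a–C4a; CO inserts into the Rh–C5 bond and reductive elimination forms C6–C7. The closest known reaction type is the Rh(I)-catalysed allenic Pauson–Khand reaction of heteroatom-tethered allenynes with a three-atom tether, which gives 4-alkylidene bicyclo[4.3.0] dienones. The nitrogen ring is closed by the C7a–C4a bond (6-exo-dig at the alkyne, with attack at the central allene carbon so that C4=C4a stays endocyclic), and the cyclopentenone is closed by the two bonds to C6, a [2+2+1] closure. No stereocentre is formed: 6 is achiral by design, because C4, C4a, C7 and C7a are written later by hydrogen from one face. The selectivity needed is for the distal over the proximal allene π-bond; Rh(I) chooses the distal bond, and the proximal bond is also 1,1-disubstituted, so its use would force a quaternary C4 in a 5,5-system. The position of the carbonyl (C6 between C5 and the methyl-bearing C7) is fixed by the tether. One atmosphere of CO suppresses the competing Rh-catalysed cycloisomerisation of the allenyne.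

Step 5
Reactants: 6 tert-butyl 4,7-dimethyl-6-oxo-1,3,5,6-tetrahydro-2H-cyclopenta[c]pyridine-2-carboxylate
Product: 7 tert-butyl (6R)-6-hydroxy-4,7-dimethyl-1,3,5,6-tetrahydro-2H-cyclopenta[c]pyridine-2-carboxylate
Conditions: (S)-Me-CBS oxazaborolidine (20 mol %), catecholborane, toluene, −78 °C
Reagents that add atoms: none
Why: Corey–Bakshi–Shibata reduction. The ketone binds the catalyst boron anti to its larger substituent (the tetrasubstituted C7 alkenyl branch versus C5H2) and hydride is delivered to one face, which should give the 6R carbinol, the only stereocentre introduced by a reagent in the route. The reduction is 1,2-selective and the tetrasubstituted alkenes are not hydroborated at −78 °C.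

Step 6
Reactants: 7 tert-butyl (6R)-6-hydroxy-4,7-dimethyl-1,3,5,6-tetrahydro-2H-cyclopenta[c]pyridine-2-carboxylate
Product: 8 tert-butyl (4R,4aS,6R,7R,7aR)-6-hydroxy-4,7-dimethyloctahydro-2H-cyclopenta[c]pyridine-2-carboxylate
Conditions: [Ir(cod)(PCy3)(py)]PF6 (10 mol %), H2 (1–4 atm), CH2Cl2, rt
Reagents that add atoms: none
Why: Hydroxyl-directed hydrogenation with Crabtree's catalyst, which also reduces tetrasubstituted alkenes. Iridium held by the C6 hydroxyl delivers hydrogen to the OH face of the C7=C7a/C4a=C4 diene, whether by two 1,2-additions or by 1,4- then 1,2-addition. The four new hydrogens at C7, C7a, C4a and C4 should therefore all be cis to OH, which fixes C4 (R), C4a (S) and C7a (R) from the single C6 centre; the C7 centre formed here is provisional.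

Step 7
Reactants: 8 tert-butyl (4R,4aS,6R,7R,7aR)-6-hydroxy-4,7-dimethyloctahydro-2H-cyclopenta[c]pyridine-2-carboxylate
Product: 9 tert-butyl (4R,4aS,7R,7aR)-4,7-dimethyl-6-oxooctahydro-2H-cyclopenta[c]pyridine-2-carboxylate
Conditions: Dess–Martin periodinane, CH2Cl2, 0 °C to rt
Reagents that add atoms: none
Why: Dess–Martin oxidation of the secondary alcohol under near-neutral conditions. The relay centre C6 is erased after its information has been copied to C4, C4a and C7a, which are not enolisable.

Step 8
Reactants: 9 tert-butyl (4R,4aS,7R,7aR)-4,7-dimethyl-6-oxooctahydro-2H-cyclopenta[c]pyridine-2-carboxylate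
Product: 10 tert-butyl (4R,4aS,7S,7aR)-4,7-dimethyl-6-oxooctahydro-2H-cyclopenta[c]pyridine-2-carboxylate
Conditions: DBU, toluene, rt to 40 °C
Reagents that add atoms: none
Why: Thermodynamic epimerisation α to the ketone. Enolisation moves the C7 methyl from the concave face (cis to C1, under the piperidine) to the convex face, trans to C1. The other enolisable position, C5, carries no stereocentre.

Step 9
Reactants: 10 tert-butyl (4R,4aS,7S,7aR)-4,7-dimethyl-6-oxooctahydro-2H-cyclopenta[c]pyridine-2-carboxylate
Product: 12 (4R,4aS,6S,7S,7aR)-2,4,7-trimethyloctahydro-1H-cyclopenta[c]pyridin-6-ol (6-epi-incarvilline), via N-Boc alcohol 11 (not isolated)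
Conditions: LiAlH4, THF, −78 to 0 °C; then reflux; Fieser work-up
Reagents that add atoms: none
Why: At low temperature hydride should add to the ketone from the convex β face, because the concave face is covered by C1 and C4 of the piperidine and small hydrides add syn to a pseudo-equatorial α-methyl. This gives the 6S alcohol with OH trans to the C7 methyl. At reflux the carbamate is reduced to N–CH3 (the known Boc-to-N-methyl reduction).

Step 10
Reactants: 13 geranyl acetate
Product: 14 (2E,6E)-8-hydroxy-3,7-dimethylocta-2,6-dien-1-yl acetate
Conditions: SeO2 (cat.), t-BuOOH, salicylic acid (cat.), CH2Cl2, rt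
Reagents that add atoms: tert-butyl hydroperoxide, CC(C)(C)OO (oxygen relayed through selenium dioxide, O=[Se]=O)
Why: Selenium dioxide allylic oxidation (ene reaction, then [2,3]-shift) attacks the E-methyl of the terminal trisubstituted alkene and sets the 6E geometry. The acetate deactivates the C2=C3 alkene.

Step 11
Reactants: 14 (2E,6E)-8-hydroxy-3,7-dimethylocta-2,6-dien-1-yl acetate
Product: 15 (2E,6E)-2,6-dimethylocta-2,6-diene-1,8-diol
Conditions: K2CO3, MeOH, rt
Reagents that add atoms: none
Why: Base-catalysed transesterification removes the acetate without touching either alkene.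

Step 12
Reactants: 15 (2E,6E)-2,6-dimethylocta-2,6-diene-1,8-diol
Product: 16 (2E,6E)-2,6-dimethylocta-2,6-dienedial
Conditions: MnO2, CH2Cl2, rt
Reagents that add atoms: none
Why: Manganese dioxide oxidises both allylic alcohols to the enals and is known to preserve trisubstituted alkene geometry.

Step 13
Reactants: 16 (2E,6E)-2,6-dimethylocta-2,6-dienedial
Product: 17 (2E,6E)-2,6-dimethylocta-2,6-dienedioic acid
Conditions: NaClO2, NaH2PO4, 2-methyl-2-butene, t-BuOH/H2O, rt
Reagents that add atoms: sodium chlorite, [Na+].[O-]Cl=O
Why: Pinnick oxidation converts enals to enoic acids without isomerising or chlorinating the alkenes; the hypochlorite formed is trapped by the scavenger alkene.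

Step 14
Reactants: 12 (4R,4aS,6S,7S,7aR)-2,4,7-trimethyloctahydro-1H-cyclopenta[c]pyridin-6-ol (2.2 equiv); 17 (2E,6E)-2,6-dimethylocta-2,6-dienedioic acid
Product: 20 bis[(4R,4aS,6R,7S,7aR)-2,4,7-trimethyloctahydro-1H-cyclopenta[c]pyridin-6-yl] (2E,6E)-2,6-dimethylocta-2,6-dienedioate (target), via C1 monoester 18 (not isolated), via C8 monoester 19 (not isolated)
Conditions: PPh3, DIAD, THF, 0 °C to rt
Reagents that add atoms: none
Why: Double Mitsunobu esterification. Each alkoxyphosphonium ion of 12 is displaced by a carboxylate of 17 in an SN2 step from the open convex face, with inversion, so both ester C–O bonds form and both C6 centres become R in one operation. Participation by N2 is excluded geometrically because the leaving group sits on the concave, nitrogen-side face, and the E-enoates are not touched.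

## Compound list

1 | but-2-yn-1-amine hydrochloride | CC#CCN.Cl | starting material
2 | tert-butyl but-2-yn-1-ylcarbamate | CC#CCNC(=O)OC(C)(C)C | intermediate
3 | 1,4-dichlorobut-2-yne | ClCC#CCCl | starting material
4 | tert-butyl but-2-yn-1-yl(4-chlorobut-2-yn-1-yl)carbamate | CC#CCN(CC#CCCl)C(=O)OC(C)(C)C | intermediate
5 | tert-butyl but-2-yn-1-yl(2-methylbuta-2,3-dien-1-yl)carbamate | CC#CCN(CC(C)=C=C)C(=O)OC(C)(C)C | intermediate
6 | tert-butyl 4,7-dimethyl-6-oxo-1,3,5,6-tetrahydro-2H-cyclopenta[c]pyridine-2-carboxylate (achiral) | O=C1CC2=C(C)CN(C(=O)OC(C)(C)C)CC2=C1C | intermediate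
7 | tert-butyl (6R)-6-hydroxy-4,7-dimethyl-1,3,5,6-tetrahydro-2H-cyclopenta[c]pyridine-2-carboxylate | O[C@@H]1CC2=C(C)CN(C(=O)OC(C)(C)C)CC2=C1C | intermediate
8 | tert-butyl (4R,4aS,6R,7R,7aR)-6-hydroxy-4,7-dimethyloctahydro-2H-cyclopenta[c]pyridine-2-carboxylate | O[C@@H]1C[C@@H]2[C@@H](CN(C(=O)OC(C)(C)C)C[C@@H]2C)[C@H]1C | intermediate
9 | tert-butyl (4R,4aS,7R,7aR)-4,7-dimethyl-6-oxooctahydro-2H-cyclopenta[c]pyridine-2-carboxylate | O=C1C[C@@H]2[C@@H](CN(C(=O)OC(C)(C)C)C[C@@H]2C)[C@H]1C | intermediate
10 | tert-butyl (4R,4aS,7S,7aR)-4,7-dimethyl-6-oxooctahydro-2H-cyclopenta[c]pyridine-2-carboxylate | O=C1C[C@@H]2[C@@H](CN(C(=O)OC(C)(C)C)C[C@@H]2C)[C@@H]1C | intermediate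
11 | tert-butyl (4R,4aS,6S,7S,7aR)-6-hydroxy-4,7-dimethyloctahydro-2H-cyclopenta[c]pyridine-2-carboxylate (formed as its aluminium alkoxide, not isolated) | O[C@H]1C[C@@H]2[C@@H](CN(C(=O)OC(C)(C)C)C[C@@H]2C)[C@@H]1C | intermediate
12 | (4R,4aS,6S,7S,7aR)-2,4,7-trimethyloctahydro-1H-cyclopenta[c]pyridin-6-ol (6-epi-incarvilline) | O[C@H]1C[C@@H]2[C@@H](CN(C)C[C@@H]2C)[C@@H]1C | intermediate
13 | geranyl acetate, (2E)-3,7-dimethylocta-2,6-dien-1-yl acetate | CC(C)=CCC/C(C)=C/COC(C)=O | starting material
14 | (2E,6E)-8-hydroxy-3,7-dimethylocta-2,6-dien-1-yl acetate | CC(=O)OC/C=C(\C)CC/C=C(\C)CO | intermediate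
15 | (2E,6E)-2,6-dimethylocta-2,6-diene-1,8-diol | OC/C=C(\C)CC/C=C(\C)CO | intermediate
16 | (2E,6E)-2,6-dimethylocta-2,6-dienedial | O=C/C=C(\C)CC/C=C(\C)C=O | intermediate
17 | (2E,6E)-2,6-dimethylocta-2,6-dienedioic acid | OC(=O)/C=C(\C)CC/C=C(\C)C(=O)O | intermediate
18 | C1 monoester: (2E,6E)-2,6-dimethyl-8-oxo-8-{[(4R,4aS,6R,7S,7aR)-2,4,7-trimethyloctahydro-1H-cyclopenta[c]pyridin-6-yl]oxy}... acid with the free acid at C8' (not isolated) | C/C(=C\C(=O)O)CC/C=C(\C)C(=O)O[C@@H]1C[C@@H]2[C@@H](CN(C)C[C@@H]2C)[C@@H]1C | intermediate
19 | C8 monoester: the regioisomeric half-ester with the free acid at C1' (not isolated) | C/C(=C\C(=O)O[C@@H]1C[C@@H]2[C@@H](CN(C)C[C@@H]2C)[C@@H]1C)CC/C=C(\C)C(=O)O | intermediate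
20 | bis[(4R,4aS,6R,7S,7aR)-2,4,7-trimethyloctahydro-1H-cyclopenta[c]pyridin-6-yl] (2E,6E)-2,6-dimethylocta-2,6-dienedioate | C/C(=C\C(=O)O[C@@H]1C[C@@H]2[C@@H](CN(C)C[C@@H]2C)[C@@H]1C)CC/C=C(\C)C(=O)O[C@@H]1C[C@@H]2[C@@H](CN(C)C[C@@H]2C)[C@@H]1C | target

## Step count and least certain steps

Total: 14 steps. Longest linear sequence: 10 steps (steps 1–9 and 14); the diacid branch (steps 10–13) is 4 steps.

**Step 4 (key step).** Most likely failure: at low CO concentration the rhodium catalyst can divert the allenyne into cycloisomerisation (Alder-ene type) or oligomerisation, and the doubly unsaturated ketone can isomerise on prolonged heating. Fallback, from 2 to 6 by an ene-yne route followed by dehydrogenation: carbamate 2 is N-alkylated (NaH, DMF) with racemic 2-methylbut-3-en-1-yl 4-methylbenzenesulfonate F1, made from the commercial alcohol and TsCl, to give the 1,7-enyne tert-butyl but-2-yn-1-yl(2-methylbut-3-en-1-yl)carbamate F2. A stoichiometric Co2(CO)8 / N-methylmorpholine N-oxide Pauson–Khand reaction closes the C7=C7a enone tert-butyl 4,7-dimethyl-6-oxo-1,3,4,4a,5,6-hexahydro-2H-cyclopenta[c]pyridine-2-carboxylate F3, whose C4/C4a stereochemistry does not matter. Chloranil in refluxing t-BuOH, which extends enones linearly through the dienol, removes H4a and H4 and returns to the achiral dienone 6.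

**Step 5.** Most likely failure: insufficient steric discrimination between the two α-branches of the ketone, giving lower enantioselectivity, or partial 1,4-reduction. Fallback, from 6 to 7 by resolution instead of asymmetric reduction: Luche reduction (NaBH4, CeCl3, MeOH) gives the racemic dienol F4. Lipase-catalysed acylation (CAL-B, vinyl acetate) should acylate the R enantiomer to the (6R)-acetate F5, which is separated from the unreacted S alcohol and methanolysed (K2CO3, MeOH) to 7.

**Step 6.** Most likely failure: hydrogen delivery without hydroxyl coordination (loss of facial fidelity, which becomes loss of enantiopurity after step 7), incomplete saturation of the two tetrasubstituted alkenes, or acid-promoted ionisation of the dienylic alcohol. Fallback, from 6 to 9, with shielding in place of direction: reduction of 6 with the (R)-oxazaborolidine gives the (6S)-dienol F6, which is silylated (TBSCl, imidazole) to F7. Heterogeneous hydrogenation (PtO2 or Rh/Al2O3, H2 under pressure) adds all four hydrogens anti to the silyl ether, giving the saturated silyl ether F8 with the same C4, C4a, C7a configuration as 8. Desilylation (TBAF) gives the (4R,4aS,6S,7R,7aR)-alcohol F9, and Dess–Martin oxidation returns to 9.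

**Step 9.** Most likely failure: the carbamate reduction stalls (N-formyl or N–H products) or facial selectivity at the ketone erodes while the mixture is heated. Fallback, from 10 to 12 with the two events separated: TFA removes the Boc group to give the secondary amino ketone F10. Reductive methylation (aqueous HCHO, NaBH(OAc)3) gives the N-methyl ketone F11, and NaBH4 in MeOH at −78 °C then reduces the ketone from the convex face to 12.

**Step 14.** Most likely failure: elimination of the activated, α-branched secondary alcohol to a cyclopentene, or a stalled second esterification with the weakly acidic enoic acid, so that the monoesters accumulate. Fallback, from 12 to 20 by inversion first and acylation second: Mitsunobu reaction of 12 with the stronger 4-nitrobenzoic acid gives the inverted (6R)-4-nitrobenzoate F12. Methanolysis (K2CO3, MeOH) gives the (6R)-alcohol F13 (the same compound as A1), and a double Yamaguchi esterification with 17 (2,4,6-trichlorobenzoyl chloride, Et3N, then DMAP, toluene) gives 20 with retention.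

## Further compounds

F1 | step 4 | 2-methylbut-3-en-1-yl 4-methylbenzenesulfonate (racemic) | C=CC(C)COS(=O)(=O)c1ccc(C)cc1
F2 | step 4 | tert-butyl but-2-yn-1-yl(2-methylbut-3-en-1-yl)carbamate (racemic) | CC#CCN(CC(C)C=C)C(=O)OC(C)(C)C
F3 | step 4 | tert-butyl 4,7-dimethyl-6-oxo-1,3,4,4a,5,6-hexahydro-2H-cyclopenta[c]pyridine-2-carboxylate (racemic, both C4/C4a diastereomers) | O=C1CC2C(C)CN(C(=O)OC(C)(C)C)CC2=C1C
F4 | step 5 | tert-butyl 6-hydroxy-4,7-dimethyl-1,3,5,6-tetrahydro-2H-cyclopenta[c]pyridine-2-carboxylate (racemic) | OC1CC2=C(C)CN(C(=O)OC(C)(C)C)CC2=C1C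
F5 | step 5 | tert-butyl (6R)-6-acetoxy-4,7-dimethyl-1,3,5,6-tetrahydro-2H-cyclopenta[c]pyridine-2-carboxylate | CC(=O)O[C@@H]1CC2=C(C)CN(C(=O)OC(C)(C)C)CC2=C1C
F6 | step 6 | tert-butyl (6S)-6-hydroxy-4,7-dimethyl-1,3,5,6-tetrahydro-2H-cyclopenta[c]pyridine-2-carboxylate | O[C@H]1CC2=C(C)CN(C(=O)OC(C)(C)C)CC2=C1C
F7 | step 6 | tert-butyl (6S)-6-[(tert-butyldimethylsilyl)oxy]-4,7-dimethyl-1,3,5,6-tetrahydro-2H-cyclopenta[c]pyridine-2-carboxylate | CC(C)(C)[Si](C)(C)O[C@H]1CC2=C(C)CN(C(=O)OC(C)(C)C)CC2=C1C
F8 | step 6 | tert-butyl (4R,4aS,6S,7R,7aR)-6-[(tert-butyldimethylsilyl)oxy]-4,7-dimethyloctahydro-2H-cyclopenta[c]pyridine-2-carboxylate | CC(C)(C)[Si](C)(C)O[C@H]1C[C@@H]2[C@@H](CN(C(=O)OC(C)(C)C)C[C@@H]2C)[C@H]1C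
F9 | step 6 | tert-butyl (4R,4aS,6S,7R,7aR)-6-hydroxy-4,7-dimethyloctahydro-2H-cyclopenta[c]pyridine-2-carboxylate | O[C@H]1C[C@@H]2[C@@H](CN(C(=O)OC(C)(C)C)C[C@@H]2C)[C@H]1C
F10 | step 9 | (4R,4aS,7S,7aR)-4,7-dimethyloctahydro-6H-cyclopenta[c]pyridin-6-one | O=C1C[C@@H]2[C@@H](CNC[C@@H]2C)[C@@H]1C
F11 | step 9 | (4R,4aS,7S,7aR)-2,4,7-trimethyloctahydro-6H-cyclopenta[c]pyridin-6-one | O=C1C[C@@H]2[C@@H](CN(C)C[C@@H]2C)[C@@H]1C
F12 | step 14 | (4R,4aS,6R,7S,7aR)-2,4,7-trimethyloctahydro-1H-cyclopenta[c]pyridin-6-yl 4-nitrobenzoate | O=C(O[C@@H]1C[C@@H]2[C@@H](CN(C)C[C@@H]2C)[C@@H]1C)c1ccc(cc1)[N+](=O)[O-]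
F13 | step 14 | (4R,4aS,6R,7S,7aR)-2,4,7-trimethyloctahydro-1H-cyclopenta[c]pyridin-6-ol | O[C@@H]1C[C@@H]2[C@@H](CN(C)C[C@@H]2C)[C@@H]1C
A1 | alternative 1 | (4R,4aS,6R,7S,7aR)-2,4,7-trimethyloctahydro-1H-cyclopenta[c]pyridin-6-ol | O[C@@H]1C[C@@H]2[C@@H](CN(C)C[C@@H]2C)[C@@H]1C
A2 | alternative 1 | (2E,6E)-2,6-dimethylocta-2,6-dienedioyl dichloride | ClC(=O)/C=C(\C)CC/C=C(\C)C(Cl)=O
A3 | alternative 1 | tert-butyl 4,7-dimethyl-6-oxo-1,3,4,6,7,7a-hexahydro-2H-cyclopenta[c]pyridine-2-carboxylate (racemic) | O=C1C=C2C(C)CN(C(=O)OC(C)(C)C)CC2C1C
A4 | alternative 2 | tert-butyl but-2-yn-1-yl[(2R)-2-methylbut-3-en-1-yl]carbamate | C=C[C@@H](C)CN(CC#CC)C(=O)OC(C)(C)C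
A5 | alternative 2 | tert-butyl (4R,4aR)-4,7-dimethyl-6-oxo-1,3,4,4a,5,6-hexahydro-2H-cyclopenta[c]pyridine-2-carboxylate | O=C1C[C@@H]2[C@@H](C)CN(C(=O)OC(C)(C)C)CC2=C1C
A6 | alternative 3 | (2R)-2-[(1S,2R,3S,4S)-4-[(tert-butyldimethylsilyl)oxy]-2-formyl-3-methylcyclopentyl]propanal | CC(C)(C)[Si](C)(C)O[C@H]1C[C@@H]([C@@H](C)C=O)[C@@H](C=O)[C@@H]1C
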